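The constants of these steps are hidden from me, so I start from the target readings of the earlier runs and ask what they allow for the flask.

in all of them: substrate 0.27 M
- red: reagent 0.243 M; free catalyst 5.4 mM; run made earlier
- violet: reagent 0.243 M; free catalyst 12 mM; run made earlier
- green: reagent 0.12 M; free catalyst 8.1 mM; run made earlier
- flask: reagent 0.243 M; free catalyst 8.1 mM

- red (time / h: target / %): 1.33: 4; 2.00: 2; 3.00: 7; 5.00: 8; 8.00: 11; 12.0: 10; 20.0: 14
- violet (time / h: target / %): 1.33: 3; 2.00: 5; 3.00: 8; 5.00: 11; 8.00: 13; 12.0: 21; 20.0: 24
- green (time / h: target / %): 1.50: 4; 5.00: 5; 8.00: 8; 12.0: 11; 20.0: 16

(each reading ± 1.5 percentage points)

- percent here means substrate units held: one spent catalyst counts as two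
- on the list of suspects stand: 2 catalyst intermediate B -> spent catalyst; reagent <-> dormant form; substrate + free catalyst <-> catalyst intermediate A; reagent + catalyst intermediate A -> catalyst intermediate B; catalyst intermediate B -> released group + catalyst intermediate C; catalyst intermediate C -> free catalyst + target
- what is bound to the catalyst counts as converted

1. apparent order in reagent when 10% of the substrate are converted (percent change of the rate of making target for one percent more reagent charged)
2. apparent order in free catalyst when 10% of the substrate are converted (percent change of the rate of making target for one percent more free catalyst charged)

In the flask the reagent is the limiting reagent, 0.243 M against 0.27 M of substrate, and its balance has two terms: one reagent per substrate converted takes 11.1% of its charge by 10% conversion, and the dormant form, a suspect on the list, may hold a further part, which target readings do not give me. Yet the summed red and violet readings grow by a factor of 2.00 from 5.00 h to 20.0 h, while time grows by a factor of 4.00. That makes 0.500 the time exponent, the percent rise of target for one percent more time.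

If target follows powers of time and of a charge, the order at fixed conversion is the order at fixed time divided by the time exponent. I sum the readings from 8.00 h to 20.0 h to blunt the scatter. Red against violet gives a fixed-time catalyst order of 0.633. Carrying red to 8.1 mM with that order and setting green against it gives a fixed-time reagent order of 0.364. A straight curve, exponent 1, gives my lower bound, 0.364 for reagent. The exponent read above gives my upper bound, 0.727. For catalyst the same bracket runs from 0.633 to 1.27.

The forecast, 0.45 and 1, with the words “Doubling the reagent therefore gives about 1.4 times the rate”, stands inside both brackets.

The flask gives 0.54 and 1.1, each inside its bracket.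

    2 catalyst intermediate B → spent catalyst (k = 380 /M/h)
    reagent ⇌ dormant form (K = 0.390, k = 0.263 /h)
    substrate + free catalyst ⇌ catalyst intermediate A (K = 3.00 /M, k = 20.5 /M/h)
    reagent + catalyst intermediate A → catalyst intermediate B (k = 14.0 /M/h)
    catalyst intermediate B → released group + catalyst intermediate C (k = 5.55 /h)
    catalyst intermediate C → free catalyst + target (k = 29.5 /h)

In the flask, half of the turnover of the reagent step up to 15.0 h is done by 5.36 h, a third of that time, while spent catalyst climbs from 12.9% at 1.50 h to 53.1% at 15.0 h. That split means a time exponent of 0.673, and 0.364 divided by it is 0.541. On the flask with twice the free catalyst, the same division forecasts a rate factor of 1.92, and that flask stores 2.15.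

(Readings and results stem from a simulated flask with constants of no real substance, and the scatter is random.)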